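**Strategy.** Everything rests on disconnecting the aryl–vinyl bond between C5 of the dihydrobenzofuran benzo ring (para to ring oxygen O1) and the β-carbon of the (E)-enone. A Mizoroki–Heck coupling joins an enantiopure (2R,3R)-5-bromo-3-aroyl-2-aryl-2,3-dihydrobenzofuran (three rings, both stereocentres in place) with a MOM-protected 2,4-dihydroxyphenyl vinyl ketone. In one operation it forms this bond, generates the E-enone and completes the carbon skeleton. The step exploits that the enone β-carbon is the free terminus of an aryl vinyl ketone and that C5 is the only carbon–halogen site. The bromide arises from an enantioselective rhodium-carbenoid C–H insertion (C2), epimerisation (C3) and aryllithium acylation of a Weinreb amide.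

Key step: step 11

Assumption (remark on the chemistry): the sense of induction of Rh2(S-PTTL)4 in step 7 is taken by analogy with closely related 5-bromo aryldiazoacetates to give the (2R)-cis product; if this substrate gave the antipode, the mirror-image catalyst Rh2(R-PTTL)4 would be used.

**Step 1**
Reactants: 1 4-bromobenzene-1,3-diol (4-bromoresorcinol)
Product: 2 1-bromo-2,4-bis(methoxymethoxy)benzene
Conditions: MOMCl (2.6 equiv), i-Pr2NEt (3 equiv), CH2Cl2, 0 °C → rt
Reagents that add atoms: chloromethyl methyl ether (MOMCl), COCCl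
Why: Williamson-type O-alkylation of both phenols by the reactive α-chloro ether should give the bis-acetal, a protecting group that tolerates the arylmagnesium and aryllithium reagents made from 2, stabilises them by ortho chelation and is removed at the end without base.

**Step 2**
Reactants: 2 1-bromo-2,4-bis(methoxymethoxy)benzene; 3 acrolein (prop-2-enal)
Product: 5 1-[2,4-bis(methoxymethoxy)phenyl]prop-2-en-1-ol (racemic), via arylmagnesium bromide 4 (not isolated)
Conditions: Mg turnings (1.5 equiv), I2 (cat.), THF, rt → 40 °C; then 3, −78 → −20 °C; NH4Cl (aq)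
Reagents that add atoms: none
Why: Magnesium insertion into the aryl C–Br bond (Grignard reagent formation) leaves the MOM acetals intact, and the ortho-alkoxy-chelated arylmagnesium bromide should add 1,2 to the enal at low temperature (Grignard carbonyl addition).

**Step 3**
Reactants: 5 1-[2,4-bis(methoxymethoxy)phenyl]prop-2-en-1-ol
Product: 6 1-[2,4-bis(methoxymethoxy)phenyl]prop-2-en-1-one
Conditions: activated MnO2 (15 equiv), CH2Cl2, rt; used at once, stored cold over BHT
Reagents that add atoms: none
Why: Manganese dioxide oxidation is selective for allylic/benzylic alcohols and should give the aryl vinyl ketone under neutral conditions that leave the MOM acetals alone.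

**Step 4**
Reactants: 7 4-(methoxymethoxy)benzaldehyde
Product: 8 [4-(methoxymethoxy)phenyl]methanol
Conditions: NaBH4, MeOH, 0 °C
Reagents that add atoms: none
Why: Borohydride reduction of an aromatic aldehyde to the benzyl alcohol is routine and leaves the acetal untouched.

**Step 5**
Reactants: 9 methyl 2-(5-bromo-2-hydroxyphenyl)acetate; 8 [4-(methoxymethoxy)phenyl]methanol
Product: 10 methyl 2-(5-bromo-2-{[4-(methoxymethoxy)phenyl]methoxy}phenyl)acetate
Conditions: PPh3, DIAD, THF, 0 °C → rt
Reagents that add atoms: none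
Why: Mitsunobu etherification of an acidic phenol with a primary benzylic alcohol should give the aryl benzyl ether and avoids the unstable electron-rich benzyl halide.

**Step 6**
Reactants: 10 methyl 2-(5-bromo-2-{[4-(methoxymethoxy)phenyl]methoxy}phenyl)acetate
Product: 11 methyl 2-(5-bromo-2-{[4-(methoxymethoxy)phenyl]methoxy}phenyl)-2-diazoacetate
Conditions: p-ABSA (1.3 equiv), DBU (1.5 equiv), MeCN, 0 °C → rt
Reagents that add atoms: 4-acetamidobenzenesulfonyl azide (p-ABSA), CC(=O)Nc1ccc(cc1)S(=O)(=O)N=[N+]=[N-]
Why: Regitz diazo transfer to the benzylic, ester-activated methylene is the standard entry to aryldiazoacetates.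

**Step 7**
Reactants: 11 methyl 2-(5-bromo-2-{[4-(methoxymethoxy)phenyl]methoxy}phenyl)-2-diazoacetate
Product: 12 methyl (2R,3S)-5-bromo-2-[4-(methoxymethoxy)phenyl]-2,3-dihydro-1-benzofuran-3-carboxylate (cis)
Conditions: Rh2(S-PTTL)4 [dirhodium tetrakis(N-phthaloyl-(S)-tert-leucinate)] (1 mol%), toluene, −60 °C
Reagents that add atoms: none
Why: Intramolecular 1,5 C–H insertion of the donor/acceptor rhodium carbenoid into the ether- and aryl-activated benzylic C–H bond closes the dihydrofuran ring; the chiral carboxylate ligands on the divalent rhodium dimer select one enantiotopic hydrogen and so set C2 as R, while the concerted insertion gives the kinetic cis (3S) ester.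

**Step 8**
Reactants: 12 methyl (2R,3S)-5-bromo-2-[4-(methoxymethoxy)phenyl]-2,3-dihydro-1-benzofuran-3-carboxylate
Product: 13 methyl (2R,3R)-5-bromo-2-[4-(methoxymethoxy)phenyl]-2,3-dihydro-1-benzofuran-3-carboxylate (trans)
Conditions: NaOMe (0.3 equiv), MeOH/THF, 0 °C → rt
Reagents that add atoms: none
Why: Base-mediated epimerisation through the ester enolate inverts only C3 (C2 carries no acidic hydrogen) and should funnel the cis ester to the thermodynamically preferred trans (2R,3R) isomer.

**Step 9**
Reactants: 13 methyl (2R,3R)-5-bromo-2-[4-(methoxymethoxy)phenyl]-2,3-dihydro-1-benzofuran-3-carboxylate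
Product: 14 (2R,3R)-5-bromo-N-methoxy-N-methyl-2-[4-(methoxymethoxy)phenyl]-2,3-dihydro-1-benzofuran-3-carboxamide
Conditions: MeNHOMe·HCl (2.5 equiv), i-PrMgCl (5 equiv), THF, −20 → 0 °C
Reagents that add atoms: N,O-dimethylhydroxylamine hydrochloride, Cl.CNOC
Why: Aminolysis of the ester by the weakly basic magnesium amide generated in the flask should give the Weinreb amide without disturbing C3, whose trans arrangement is in any case the stable one.

**Step 10**
Reactants: 14 (2R,3R)-5-bromo-N-methoxy-N-methyl-2-[4-(methoxymethoxy)phenyl]-2,3-dihydro-1-benzofuran-3-carboxamide; 2 1-bromo-2,4-bis(methoxymethoxy)benzene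
Product: 16 [2,4-bis(methoxymethoxy)phenyl]{(2R,3R)-5-bromo-2-[4-(methoxymethoxy)phenyl]-2,3-dihydro-1-benzofuran-3-yl}methanone, via aryllithium 15 (not isolated)
Conditions: 2 (1.3 equiv), n-BuLi (1.25 equiv), THF, −78 °C, 20 min; then 14, −78 → −40 °C; NH4Cl (aq) at −78 °C
Reagents that add atoms: none
Why: Bromine–lithium exchange on 2 gives the chelated aryllithium for a Weinreb ketone synthesis, in which the tetrahedral chelate should prevent over-addition and hide the acidic C3–H until the cold quench, while aryl–aryl bromine–lithium exchange at C5 is slow at −78 °C and disfavoured against the ortho-alkoxy-stabilised aryllithium.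

**Step 11**
Reactants: 16 [2,4-bis(methoxymethoxy)phenyl]{(2R,3R)-5-bromo-2-[4-(methoxymethoxy)phenyl]-2,3-dihydro-1-benzofuran-3-yl}methanone; 6 1-[2,4-bis(methoxymethoxy)phenyl]prop-2-en-1-one
Product: 17 (E)-1-[2,4-bis(methoxymethoxy)phenyl]-3-{(2R,3R)-3-[2,4-bis(methoxymethoxy)benzoyl]-2-[4-(methoxymethoxy)phenyl]-2,3-dihydro-1-benzofuran-5-yl}prop-2-en-1-one
Conditions: Pd[P(t-Bu)3]2 (5 mol%), Cy2NMe (1.5 equiv), BHT (cat.), 1,4-dioxane, 40–50 °C; 6 (2 equiv) added slowly
Reagents that add atoms: none
Why: Oxidative addition of the C5–Br bond of 16 to zerovalent palladium, migratory insertion of vinyl ketone 6 with aryl transfer to its unsubstituted terminal carbon, syn β-hydride elimination and base-mediated regeneration of zerovalent palladium form the C5–Cβ bond and the enone C=C in one catalytic cycle. The closest known reaction type is the Mizoroki–Heck arylation of vinyl ketones by aryl bromides under bulky trialkylphosphine catalysis, a standard entry to chalcones. No ring is closed and no stereocentre is created; the E geometry follows from syn insertion and syn elimination through the rotamer that places aryl and acyl anti. The step needs site selectivity among three electron-rich rings, which a C–H olefination could not provide; here the single C–Br bond fixes the site, and the carbonyl polarisation and free terminus of 6 secure β-regioselectivity. It also needs C2 and C3 to survive: C2 has no acidic hydrogen, the trans arrangement at C3 is the thermodynamic one so reversible enolisation returns the same isomer, and the hindered amine at 40–50 °C with every phenol masked as a MOM ether disfavours β-elimination of the ring oxygen, chromanone formation and quinone-methide opening.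

**Step 12**
Reactants: 17 (E)-1-[2,4-bis(methoxymethoxy)phenyl]-3-{(2R,3R)-3-[2,4-bis(methoxymethoxy)benzoyl]-2-[4-(methoxymethoxy)phenyl]-2,3-dihydro-1-benzofuran-5-yl}prop-2-en-1-one
Product: 18 (E)-1-(2,4-dihydroxyphenyl)-3-[(2R,3R)-3-(2,4-dihydroxybenzoyl)-2-(4-hydroxyphenyl)-2,3-dihydro-1-benzofuran-5-yl]prop-2-en-1-one (CNP0288976.3)
Conditions: 3 M HCl (aq), MeOH/THF, 40 °C, stopped at full conversion
Reagents that add atoms: none
Why: Acid-catalysed acetal exchange with methanol should cleave all five aryl MOM ethers in one base-free operation, leaving the enone and the already thermodynamic trans C2/C3 arrangement untouched, provided the temperature is kept low enough to avoid flavanone formation from the 2'-hydroxychalcone.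

**Compound list**
1 | 4-bromobenzene-1,3-diol (4-bromoresorcinol) | Oc1ccc(Br)c(O)c1 | starting material
2 | 1-bromo-2,4-bis(methoxymethoxy)benzene | COCOc1ccc(Br)c(OCOC)c1 | intermediate
3 | acrolein (prop-2-enal) | C=CC=O | starting material
4 | [2,4-bis(methoxymethoxy)phenyl]magnesium bromide | Br[Mg]c1ccc(OCOC)cc1OCOC | intermediate
5 | 1-[2,4-bis(methoxymethoxy)phenyl]prop-2-en-1-ol (racemic) | C=CC(O)c1ccc(OCOC)cc1OCOC | intermediate
6 | 1-[2,4-bis(methoxymethoxy)phenyl]prop-2-en-1-one | C=CC(=O)c1ccc(OCOC)cc1OCOC | intermediate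
7 | 4-(methoxymethoxy)benzaldehyde | COCOc1ccc(C=O)cc1 | starting material
8 | [4-(methoxymethoxy)phenyl]methanol | COCOc1ccc(CO)cc1 | intermediate
9 | methyl 2-(5-bromo-2-hydroxyphenyl)acetate | COC(=O)Cc1cc(Br)ccc1O | starting material
10 | methyl 2-(5-bromo-2-{[4-(methoxymethoxy)phenyl]methoxy}phenyl)acetate | COC(=O)Cc1cc(Br)ccc1OCc1ccc(OCOC)cc1 | intermediate
11 | methyl 2-(5-bromo-2-{[4-(methoxymethoxy)phenyl]methoxy}phenyl)-2-diazoacetate | COC(=O)C(=[N+]=[N-])c1cc(Br)ccc1OCc1ccc(OCOC)cc1 | intermediate
12 | methyl (2R,3S)-5-bromo-2-[4-(methoxymethoxy)phenyl]-2,3-dihydro-1-benzofuran-3-carboxylate (cis) | Brc1ccc2c(c1)[C@H](C(=O)OC)[C@H](c1ccc(OCOC)cc1)O2 | intermediate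
13 | methyl (2R,3R)-5-bromo-2-[4-(methoxymethoxy)phenyl]-2,3-dihydro-1-benzofuran-3-carboxylate (trans) | Brc1ccc2c(c1)[C@@H](C(=O)OC)[C@H](c1ccc(OCOC)cc1)O2 | intermediate
14 | (2R,3R)-5-bromo-N-methoxy-N-methyl-2-[4-(methoxymethoxy)phenyl]-2,3-dihydro-1-benzofuran-3-carboxamide | Brc1ccc2c(c1)[C@@H](C(=O)N(C)OC)[C@H](c1ccc(OCOC)cc1)O2 | intermediate
15 | [2,4-bis(methoxymethoxy)phenyl]lithium | [Li]c1ccc(OCOC)cc1OCOC | intermediate
16 | [2,4-bis(methoxymethoxy)phenyl]{(2R,3R)-5-bromo-2-[4-(methoxymethoxy)phenyl]-2,3-dihydro-1-benzofuran-3-yl}methanone | Brc1ccc2c(c1)[C@@H](C(=O)c1ccc(OCOC)cc1OCOC)[C@H](c1ccc(OCOC)cc1)O2 | intermediate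
17 | (E)-1-[2,4-bis(methoxymethoxy)phenyl]-3-{(2R,3R)-3-[2,4-bis(methoxymethoxy)benzoyl]-2-[4-(methoxymethoxy)phenyl]-2,3-dihydro-1-benzofuran-5-yl}prop-2-en-1-one | O=C(/C=C/c1ccc2c(c1)[C@@H](C(=O)c1ccc(OCOC)cc1OCOC)[C@H](c1ccc(OCOC)cc1)O2)c1ccc(OCOC)cc1OCOC | intermediate
18 | (E)-1-(2,4-dihydroxyphenyl)-3-[(2R,3R)-3-(2,4-dihydroxybenzoyl)-2-(4-hydroxyphenyl)-2,3-dihydro-1-benzofuran-5-yl]prop-2-en-1-one | O=C(/C=C/c1ccc2c(c1)[C@@H](C(=O)c1ccc(O)cc1O)[C@H](c1ccc(O)cc1)O2)c1ccc(O)cc1O | target

**Step count.** Total: 12 steps. Longest linear sequence: 9 steps (7 → 8 → 10 → 11 → 12 → 13 → 14 → 16 → 17 → 18; steps 4–12).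

**Steps most likely to fail**

Step 11 (key coupling). The vinyl ketone may oligomerise under the amine/phosphine conditions, oxidative addition to the electron-rich C5–Br bond may be slow, or enolisation at C3 may be followed by β-elimination that opens the dihydrofuran ring. The fallback sets out from 16 and is base-free. Stille vinylation (tributyl(vinyl)stannane, Pd(PPh3)4, toluene, 100 °C) should give [2,4-bis(methoxymethoxy)phenyl]{(2R,3R)-5-ethenyl-2-[4-(methoxymethoxy)phenyl]-2,3-dihydro-1-benzofuran-3-yl}methanone F1. Olefin cross-metathesis of this styrene with an excess of 6 (Hoveyda–Grubbs second-generation catalyst, CH2Cl2, 40 °C) should then deliver the E-enone and return to the route at 17.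

Step 10 (ketone formation). The aryllithium may deprotonate C3 of the amide instead of adding, with subsequent β-elimination of the ring aryloxide, or bromine–lithium exchange may occur at C5. The fallback sets out from 13. i-Bu2AlH (toluene, −78 °C) should give (2R,3R)-5-bromo-2-[4-(methoxymethoxy)phenyl]-2,3-dihydro-1-benzofuran-3-carbaldehyde F2. The much faster 1,2-addition of aryllithium 15 (from 2 and n-BuLi, THF, −78 °C, as in step 10) should give [2,4-bis(methoxymethoxy)phenyl]{(2R,3S)-5-bromo-2-[4-(methoxymethoxy)phenyl]-2,3-dihydro-1-benzofuran-3-yl}methanol F3 as a mixture of carbinol epimers; the ring keeps the trans arrangement of 13, and the C3 descriptor changes only because the priority order of its substituents changes. Dess–Martin periodinane (NaHCO3, CH2Cl2, rt) should oxidise it to the ketone, rejoining the route at 16.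

Step 7 (C–H insertion). Discrimination of the enantiotopic benzylic hydrogens may be insufficient on this substrate, or the carbenoid may dimerise. The fallback sets out from 11. Achiral Rh2(OAc)4 (CH2Cl2, rt) should give racemic methyl cis-5-bromo-2-[4-(methoxymethoxy)phenyl]-2,3-dihydro-1-benzofuran-3-carboxylate F4. NaOMe/MeOH should epimerise it to racemic methyl trans-5-bromo-2-[4-(methoxymethoxy)phenyl]-2,3-dihydro-1-benzofuran-3-carboxylate F5. Preparative chromatography on a chiral stationary phase (SFC) should then separate the (2R,3R) enantiomer, returning to the route at 13.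

**Further compounds**
F1 | step 11 | [2,4-bis(methoxymethoxy)phenyl]{(2R,3R)-5-ethenyl-2-[4-(methoxymethoxy)phenyl]-2,3-dihydro-1-benzofuran-3-yl}methanone | C=Cc1ccc2c(c1)[C@@H](C(=O)c1ccc(OCOC)cc1OCOC)[C@H](c1ccc(OCOC)cc1)O2
F2 | step 10 | (2R,3R)-5-bromo-2-[4-(methoxymethoxy)phenyl]-2,3-dihydro-1-benzofuran-3-carbaldehyde | Brc1ccc2c(c1)[C@@H](C=O)[C@H](c1ccc(OCOC)cc1)O2
F3 | step 10 | [2,4-bis(methoxymethoxy)phenyl]{(2R,3S)-5-bromo-2-[4-(methoxymethoxy)phenyl]-2,3-dihydro-1-benzofuran-3-yl}methanol (both carbinol epimers; trans ring arrangement as in 13) | Brc1ccc2c(c1)[C@@H](C(O)c1ccc(OCOC)cc1OCOC)[C@H](c1ccc(OCOC)cc1)O2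
F4 | step 7 | racemic methyl cis-5-bromo-2-[4-(methoxymethoxy)phenyl]-2,3-dihydro-1-benzofuran-3-carboxylate (both enantiomers) | Brc1ccc2c(c1)[C@H](C(=O)OC)[C@H](c1ccc(OCOC)cc1)O2.Brc1ccc2c(c1)[C@@H](C(=O)OC)[C@@H](c1ccc(OCOC)cc1)O2
F5 | step 7 | racemic methyl trans-5-bromo-2-[4-(methoxymethoxy)phenyl]-2,3-dihydro-1-benzofuran-3-carboxylate (both enantiomers) | Brc1ccc2c(c1)[C@@H](C(=O)OC)[C@H](c1ccc(OCOC)cc1)O2.Brc1ccc2c(c1)[C@H](C(=O)OC)[C@@H](c1ccc(OCOC)cc1)O2
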